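- The ratio I started from was the early rate of the red run over that of the ochre run: 1.94 for 4.00 times the substrate.

| setting | ochre | red | flask |
|---|---|---|---|
| substrate | 0.25 M | 1 M | 0.50 M |
| reagent in the second phase | 0.45 M | 0.45 M | 0.450 M |
| remark | run made earlier | run made earlier |  |
| time |  |  | 6.0 min |
| volume of the second phase over the first |  |  | 0.50 |

| run | time / min | target / % |
|---|---|---|
| ochre | 1.33 | 14.8 |
| ochre | 2.50 | 25.1 |
| ochre | 4.00 | 28.0 |
| ochre | 5.00 | 27.5 |
| ochre | 6.00 | 25.0 |
| red | 0.500 | 2.7 |
| red | 0.833 | 4.7 |
| red | 1.50 | 7.9 |
| red | 3.00 | 12.3 |
| red | 6.00 | 16.6 |

(readings scatter by 0.3 percentage points)

- in the second phase: reagent in the second phase; everything else is in the first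
- charges count per volume of the first phase; a concentration in a rate is the amount of a species over the volume of its own phase; every rate counts per litre of the first phase
- what was read earlier has a scatter of 0.3 percentage points, one standard deviation
- candidate steps: substrate <-> dormant form; target <-> isomer of the product; reagent in the reaction phase <-> reagent in the second phase; substrate + reagent in the reaction phase -> target; reagent in the reaction phase + target -> over-reacted product
- the earlier runs hold the two phases in the same ratio of volumes as the flask asked about

* amount of target at 6.0 min, in percent of the substrate charged
* the change that raises the amount of target at 6.0 min, in percent of the substrate charged most ("none" if none brings more than 2 percentage points) (epsilon / gamma / none)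
* amount of target at 6.0 min, in percent of the substrate charged, after gamma

- epsilon: doubling the transfer coefficient of the reagent in the second phase, all else as stated
- gamma: doubling the amount of reagent in the second phase, all else as stated

- So I reckoned per charge. Up to its first reading the ochre run turned 0.111 min⁻¹ of its charge into target, and the red run, up to its own first reading, 0.0540 min⁻¹.
- The flask's substrate charge equals the geometric mean of the two charges, 0.500 M, so I took the geometric mean of those two readings as the flask's early fractional rate, 0.0775 min⁻¹: the share of the charge turned into target per minute at the start, used as a pseudo-first-order constant and carrying the scatter of its readings.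
- With the main step by itself, I reckoned the fraction not yet turned at 6.0 min as 62.8%, so I had 37.2% target.
- Then I added the loss of target. At the highest reading of the ochre run, 28.0% at 4.00 min, I took making and loss to balance, which gave me a loss constant of 0.255 min⁻¹, an estimate that carries the scatter of the readings. Carried to the flask, that lowered my number to 18.0%.
- The rest, meaning transfer, dormant form and isomer, I took from the runs as they stood: the same mean of their readings at 6.00 min gave 20.4%, and that was my reckoning.
- The forecast differed from my reckoning: 22.5%, with gamma as the best change and 26% after gamma, adding “This ranking is a close call”.
- The flask gave 23.5%, and epsilon was the best change, with a gain of 3.4 percentage points, larger than the 0.46 points of gamma, which reached 23.9%.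

    substrate ⇌ dormant form (K = 7.80, k = 0.00370 s⁻¹)
    target ⇌ isomer of the product (K = 0.520, k = 0.00460 s⁻¹)
    reagent in the reaction phase ⇌ reagent in the second phase, rate k3*([reagent in the reaction phase] - [reagent in the second phase]/K3) per volume of the first phase (partition coefficient = 1.20, kL = 0.00190 s⁻¹)
    substrate + reagent in the reaction phase → target (k = 0.0910 L mol⁻¹ s⁻¹)
    reagent in the reaction phase + target → over-reacted product (k = 0.0290 L mol⁻¹ s⁻¹)

- In this flask at 2.14 min, each step taken net, target was made 2.45 times faster than it was used up. At 0.600 min the fraction left by the early fractional rate gave 4.54% target, and the flask held 4.26%. In the neighbouring flask, with the same charges read at 2.5 min, the same reckoning gave 17.6%, and target stood at 18.1%.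

(The runs were generated by integration for substances that don't exist; the scatter is artificial.)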